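**Retrosynthetic overview**

1. End-game: the target (cis-fused 3a,6a-dihydropentalene-1,6-dione, 3aS,6aS) is traced back through its heptamethyl ether to a C2-silylated bicycle, so only ether cleavage and C2 protodesilylation remain after the key step.
2. Key disconnection: ring 1 (C1–C2–C3–C3a–C6a) is opened at C1–C2 and, at the same time, at the exocyclic C3–C(α-styryl) bond. This leaves a ring-2 cyclopentenone carrying a silylalkyne (C2≡C3) on C3a and a methyl ester (C1) on C6a, cis to each other, plus an (E)-styrylboronic acid.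
3. Enabling feature: ring 1 is a cyclopent-2-enone whose C1 carbonyl sits on the carbinol carbon C6a and whose C3 sits on C3a, with C2 unsubstituted and the styryl group on C3 trans to C1 across C2=C3. The unit C1(=O)–C2=C3 is therefore the product of an anti alkenyl-acylation of a C3a-bound alkyne by a C6a-bound ester.
4. Ring 2 (C3a–C4–C5–C6–C6a, the 2,3-diarylcyclopentenone) comes from an enantioselective Nazarov cyclisation (C3a–C4 bond) of an alkylidene β-keto ester, itself assembled by Perkin condensation, malonate C-acylation and Knoevenagel condensation with a silylpropynal. The C6a–OH is installed by enolate oxygenation anti to the alkyne.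
5. Order of ring formation: ring 2 (step 4), then ring 1 (step 7).

Key step: step 7

Assumption: the sense of induction of the chiral copper catalyst in step 4 cannot be predicted for this substrate, so the ligand antipode that gives the (5R) ester is used; all later stereochemistry follows from that centre.

**Route**

Step 1
Reactants: 1 3,5-dimethoxybenzaldehyde; 2 3,4,5-trimethoxyphenylacetic acid
Product: 3 (E)-3-(3,5-dimethoxyphenyl)-2-(3,4,5-trimethoxyphenyl)prop-2-enoic acid
Conditions: Ac2O, Et3N, 110 °C; then H2O, aq. HCl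
Reagents that add atoms: none
Why: Perkin condensation (aldol addition of the arylacetic enolate to the aldehyde, then elimination); α-arylcinnamic acids are expected as the (E)-acids with the two aryl groups cis, which places the 3,5-dimethoxyphenyl group outward for step 4.

Step 2
Reactants: 3 (E)-3-(3,5-dimethoxyphenyl)-2-(3,4,5-trimethoxyphenyl)prop-2-enoic acid
Product: 5 methyl (E)-5-(3,5-dimethoxyphenyl)-3-oxo-4-(3,4,5-trimethoxyphenyl)pent-4-enoate, via acyl imidazolide 4 (not isolated)
Conditions: CDI, THF, rt; then KO2CCH2CO2Me, MgCl2, Et3N, MeCN, rt → 45 °C; aq. HCl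
Reagents that add atoms: potassium monomethyl malonate, COC(=O)CC(=O)[O-].[K+]; 1,1'-carbonyldiimidazole, O=C(n1ccnc1)n1ccnc1 (imidazolyl group of 4 only)
Why: Claisen-type C-acylation of the magnesium malonate half-ester by the acyl imidazolide, with decarboxylation on acidification, should give the β-keto ester without touching the hindered trisubstituted alkene.

Step 3
Reactants: 5 methyl (E)-5-(3,5-dimethoxyphenyl)-3-oxo-4-(3,4,5-trimethoxyphenyl)pent-4-enoate; 6 3-(trimethylsilyl)prop-2-ynal
Product: 7 methyl 2-[(E)-3-(3,5-dimethoxyphenyl)-2-(3,4,5-trimethoxyphenyl)prop-2-enoyl]-5-(trimethylsilyl)pent-2-en-4-ynoate (E/Z mixture at the new C2=C3 bond expected)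
Conditions: ethylenediammonium diacetate (10 mol %), 4 Å MS, CH2Cl2, 0 °C → rt
Reagents that add atoms: none
Why: Knoevenagel condensation at the doubly activated methylene; the geometry of the new alkylidene does not matter because it equilibrates under the Lewis acid of step 4.

Step 4
Reactants: 7 methyl 2-[(E)-3-(3,5-dimethoxyphenyl)-2-(3,4,5-trimethoxyphenyl)prop-2-enoyl]-5-(trimethylsilyl)pent-2-en-4-ynoate
Product: 8 methyl (1R,5R)-4-(3,5-dimethoxyphenyl)-2-oxo-3-(3,4,5-trimethoxyphenyl)-5-[(trimethylsilyl)ethynyl]cyclopent-3-ene-1-carboxylate (ester trans to the alkynyl group)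
Conditions: Cu(SbF6)2 (10 mol %), chiral tert-butyl-bis(oxazoline) ligand (11 mol %, antipode giving 5R), CH2Cl2, rt
Reagents that add atoms: none
Why: Catalytic asymmetric Nazarov cyclisation: two-point chelation of the β-keto ester to the chiral Cu(II) complex triggers a conrotatory 4π closure that forms the C4–C5 bond of ring 2 with catalyst-controlled torquoselectivity (sets C5), proton loss from C4 next to the aryl-stabilised terminus gives the tetrasubstituted enone, and the enolisable C1 settles trans to the alkyne.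

Step 5
Reactants: 8 methyl (1R,5R)-4-(3,5-dimethoxyphenyl)-2-oxo-3-(3,4,5-trimethoxyphenyl)-5-[(trimethylsilyl)ethynyl]cyclopent-3-ene-1-carboxylate
Product: 10 methyl (1R,5R)-4-(3,5-dimethoxyphenyl)-1-hydroxy-2-oxo-3-(3,4,5-trimethoxyphenyl)-5-[(trimethylsilyl)ethynyl]cyclopent-3-ene-1-carboxylate (OH trans and CO2Me cis to the alkynyl group), via potassium enolate 9 (not isolated)
Conditions: KHMDS (1.05 equiv), THF, −78 °C; then (±)-2-(phenylsulfonyl)-3-phenyloxaziridine, −78 °C; AcOH quench
Reagents that add atoms: 2-(phenylsulfonyl)-3-phenyloxaziridine, O=S(=O)(c1ccccc1)N1OC1c1ccccc1; KHMDS, C[Si](C)(C)[N-][Si](C)(C)C.[K+] (potassium of 9 only)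
Why: Electrophilic α-hydroxylation of a β-keto ester enolate by an N-sulfonyloxaziridine; oxygen should be delivered to the enolate face anti to the alkynyl group on the adjacent C5, which sets C1 with the ester cis to the alkyne, and any minor diastereomer is removed by chromatography.

Step 6
Reactants: 11 1-ethynyl-3,5-dimethoxybenzene
Product: 13 (E)-[2-(3,5-dimethoxyphenyl)ethenyl]boronic acid, via catechol boronate 12 (not isolated)
Conditions: catecholborane, neat, 70 °C; then H2O, rt
Reagents that add atoms: catecholborane, B1Oc2ccccc2O1; water, O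
Why: syn, anti-Markovnikov hydroboration of a terminal alkyne gives the (E)-alkenylboronate, which is hydrolysed to the boronic acid.

Step 7
Reactants: 10 methyl (1R,5R)-4-(3,5-dimethoxyphenyl)-1-hydroxy-2-oxo-3-(3,4,5-trimethoxyphenyl)-5-[(trimethylsilyl)ethynyl]cyclopent-3-ene-1-carboxylate; 13 (E)-[2-(3,5-dimethoxyphenyl)ethenyl]boronic acid
Product: 14 (3aR,6aR)-4-(3,5-dimethoxyphenyl)-3-[(E)-2-(3,5-dimethoxyphenyl)ethenyl]-6a-hydroxy-5-(3,4,5-trimethoxyphenyl)-2-(trimethylsilyl)-3a,6a-dihydropentalene-1,6-dione (cis-fused; same spatial arrangement as the target, the descriptors are R only because silicon raises the CIP rank of C3 and C1)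
Conditions: Ni(OAc)2·4H2O (10 mol %), 2-[2-(diphenylphosphino)ethyl]pyridine (10 mol %), 13 (2 equiv), degassed CF3CH2OH, 80 °C
Reagents that add atoms: none
Why: Proposed new method: transmetalation of 13 to Ni(II) gives an (E)-styrylnickel species that inserts the alkyne syn, forming the C3–C(styryl) bond and placing nickel on the silicon-bearing C2; the first-formed alkenylnickel has Ni trans to C3a, reversible E/Z isomerisation delivers the isomer whose C2–Ni bond adds to the cis ester carbonyl C1, and loss of methoxide from the nickel hemiketalate gives the C1 ketone and returns Ni(II)–OMe for the next transmetalation (redox-neutral cycle). The closest known reaction type is the nickel-catalysed anti-carbometallative cyclisation of alkyne-tethered esters and ketones with arylboronic acids, which turns aryl alkynes into 2,3-diarylcyclopent-2-enones; new here are the alkenylboron partner and the C-silyl alkyne. Ring 1 is closed in the 5-exo-trig mode (C2 onto the ester C1=O, C2–C1 bond), so one operation forms the C3–styryl bond, the C1–C2 bond and the complete ring-1 enone from a monocycle. No stereocentre is created: the cis ring fusion follows from the cis C3a-alkynyl/C6a-ester relationship set in steps 4 and 5, and the (E)-styryl geometry is carried over from 13 with retention. The step needs regioselective insertion (secured by silicon, which takes the metal on its own carbon), net anti addition across C2≡C3 (secured by the E/Z isomerisation, since only the cyclisable isomer is drained) and attack on the exocyclic ester rather than the ring ketone C6 (that would give a strained bicyclo[2.2.1]heptadiene alkoxide).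

Step 8
Reactants: 14 (3aR,6aR)-4-(3,5-dimethoxyphenyl)-3-[(E)-2-(3,5-dimethoxyphenyl)ethenyl]-6a-hydroxy-5-(3,4,5-trimethoxyphenyl)-2-(trimethylsilyl)-3a,6a-dihydropentalene-1,6-dione
Product: 15 (3aS,6aS)-4-(3,5-dimethoxyphenyl)-3-[(E)-2-(3,5-dimethoxyphenyl)ethenyl]-6a-hydroxy-5-(3,4,5-trimethoxyphenyl)-3a,6a-dihydropentalene-1,6-dione
Conditions: CF3CO2H (10 equiv), CH2Cl2, 0 °C
Reagents that add atoms: none
Why: ipso-Protodesilylation of a vinylsilane: protonation at C2 (the enone α-carbon) gives a cation at C3 that is β to silicon and dienylic, and loss of the silyl group restores the enone without involving C3a or C6a.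

Step 9
Reactants: 15 (3aS,6aS)-4-(3,5-dimethoxyphenyl)-3-[(E)-2-(3,5-dimethoxyphenyl)ethenyl]-6a-hydroxy-5-(3,4,5-trimethoxyphenyl)-3a,6a-dihydropentalene-1,6-dione
Product: 16 (3aS,6aS)-4-(3,5-dihydroxyphenyl)-3-[(E)-2-(3,5-dihydroxyphenyl)ethenyl]-6a-hydroxy-5-(3,4,5-trihydroxyphenyl)-3a,6a-dihydropentalene-1,6-dione (CNP0306657.1)
Conditions: BBr3 (15 equiv), CH2Cl2, −78 → 0 °C; MeOH, then H2O
Reagents that add atoms: none
Why: Lewis-acid cleavage of the seven aryl methyl ethers (O–B complexation, bromide attack at methyl, hydrolysis of the aryl borates); the tertiary carbinol flanked by two carbonyl groups cannot ionise and neither stereocentre is involved.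

**Compound list**

1 | 3,5-dimethoxybenzaldehyde | COc1cc(C=O)cc(OC)c1 | starting material
2 | 3,4,5-trimethoxyphenylacetic acid | COc1cc(CC(=O)O)cc(OC)c1OC | starting material
3 | (E)-3-(3,5-dimethoxyphenyl)-2-(3,4,5-trimethoxyphenyl)prop-2-enoic acid | OC(=O)/C(c1cc(OC)c(OC)c(OC)c1)=C/c1cc(OC)cc(OC)c1 | intermediate
4 | (E)-3-(3,5-dimethoxyphenyl)-1-(imidazol-1-yl)-2-(3,4,5-trimethoxyphenyl)prop-2-en-1-one (acyl imidazolide, not isolated) | O=C(n1ccnc1)/C(c1cc(OC)c(OC)c(OC)c1)=C/c1cc(OC)cc(OC)c1 | intermediate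
5 | methyl (E)-5-(3,5-dimethoxyphenyl)-3-oxo-4-(3,4,5-trimethoxyphenyl)pent-4-enoate | COC(=O)CC(=O)/C(c1cc(OC)c(OC)c(OC)c1)=C/c1cc(OC)cc(OC)c1 | intermediate
6 | 3-(trimethylsilyl)prop-2-ynal | C[Si](C)(C)C#CC=O | starting material
7 | methyl 2-[(E)-3-(3,5-dimethoxyphenyl)-2-(3,4,5-trimethoxyphenyl)prop-2-enoyl]-5-(trimethylsilyl)pent-2-en-4-ynoate (E/Z mixture at C2=C3) | COC(=O)C(=CC#C[Si](C)(C)C)C(=O)/C(c1cc(OC)c(OC)c(OC)c1)=C/c1cc(OC)cc(OC)c1 | intermediate
8 | methyl (1R,5R)-4-(3,5-dimethoxyphenyl)-2-oxo-3-(3,4,5-trimethoxyphenyl)-5-[(trimethylsilyl)ethynyl]cyclopent-3-ene-1-carboxylate | C[Si](C)(C)C#C[C@H]1C(c2cc(OC)cc(OC)c2)=C(c2cc(OC)c(OC)c(OC)c2)C(=O)[C@@H]1C(=O)OC | intermediate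
9 | potassium enolate of 8 (C1=C2 enolate, 5S; not isolated) | C[Si](C)(C)C#C[C@H]1C(c2cc(OC)cc(OC)c2)=C(c2cc(OC)c(OC)c(OC)c2)C([O-])=C1C(=O)OC.[K+] | intermediate
10 | methyl (1R,5R)-4-(3,5-dimethoxyphenyl)-1-hydroxy-2-oxo-3-(3,4,5-trimethoxyphenyl)-5-[(trimethylsilyl)ethynyl]cyclopent-3-ene-1-carboxylate | C[Si](C)(C)C#C[C@H]1C(c2cc(OC)cc(OC)c2)=C(c2cc(OC)c(OC)c(OC)c2)C(=O)[C@@]1(O)C(=O)OC | intermediate
11 | 1-ethynyl-3,5-dimethoxybenzene | COc1cc(C#C)cc(OC)c1 | starting material
12 | 2-[(E)-2-(3,5-dimethoxyphenyl)ethenyl]-1,3,2-benzodioxaborole (catechol boronate, not isolated) | COc1cc(/C=C/B2Oc3ccccc3O2)cc(OC)c1 | intermediate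
13 | (E)-[2-(3,5-dimethoxyphenyl)ethenyl]boronic acid | COc1cc(/C=C/B(O)O)cc(OC)c1 | intermediate
14 | (3aR,6aR)-4-(3,5-dimethoxyphenyl)-3-[(E)-2-(3,5-dimethoxyphenyl)ethenyl]-6a-hydroxy-5-(3,4,5-trimethoxyphenyl)-2-(trimethylsilyl)-3a,6a-dihydropentalene-1,6-dione | O=C1C([Si](C)(C)C)=C(/C=C/c2cc(OC)cc(OC)c2)[C@H]2C(c3cc(OC)cc(OC)c3)=C(c3cc(OC)c(OC)c(OC)c3)C(=O)[C@@]12O | intermediate
15 | (3aS,6aS)-4-(3,5-dimethoxyphenyl)-3-[(E)-2-(3,5-dimethoxyphenyl)ethenyl]-6a-hydroxy-5-(3,4,5-trimethoxyphenyl)-3a,6a-dihydropentalene-1,6-dione | O=C1C=C(/C=C/c2cc(OC)cc(OC)c2)[C@H]2C(c3cc(OC)cc(OC)c3)=C(c3cc(OC)c(OC)c(OC)c3)C(=O)[C@@]12O | intermediate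
16 | (3aS,6aS)-4-(3,5-dihydroxyphenyl)-3-[(E)-2-(3,5-dihydroxyphenyl)ethenyl]-6a-hydroxy-5-(3,4,5-trihydroxyphenyl)-3a,6a-dihydropentalene-1,6-dione | O=C1C=C(/C=C/c2cc(O)cc(O)c2)[C@H]2C(c3cc(O)cc(O)c3)=C(c3cc(O)c(O)c(O)c3)C(=O)[C@@]12O | target

**Step count and risks**

Total steps: 9. Longest linear sequence: 8 steps (1 → 3 → 5 → 7 → 8 → 10 → 14 → 15 → 16; steps 1–5 and 7–9).

Three steps most likely to fail:

1. Step 7 (proposed new method). The styryl group may be transferred to the silicon-bearing alkyne carbon instead of C3, the alkenylnickel may be protonated before it isomerises and closes, or protodeboronation of 13 may outrun insertion. The fallback uses known reactions only, sets out from 10 and returns at 15, replacing steps 7 and 8. Gold(I)-catalysed Markovnikov hydration of the alkynylsilane with loss of silicon ((Ph3P)AuNTf2, aqueous MeOH, 50 °C) should give the methyl ketone F1. Intramolecular Claisen condensation of its acetyl methyl group onto the ester (KOtBu, THF, 0 °C) should give the bicyclic trione F2, present mainly as its enol; C5 is epimerisable under these conditions, so only the cis-fused product can form. O-Triflation with PhNTf2/Et3N at the less hindered C3 oxygen (the C1 oxygen is flanked by the quaternary carbinol) should give the enol triflate F3, with any regioisomer separated. Suzuki–Miyaura coupling of F3 with 13 (Pd(PPh3)4, K3PO4, dioxane–H2O, 60 °C) then makes the same C3–styryl bond and gives 15.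

2. Step 4. The torquoselectivity may be insufficient on a dienone whose donor alkene is only aryl-substituted, or the copper catalyst may be diverted by π-coordination to the conjugated enyne. The fallback sets out from 7 and returns at 10, moving the stereocontrol from the electrocyclisation to the oxygenation. An achiral, purely oxophilic promoter (Sc(OTf)3, CH2Cl2, rt) should give the racemic trans keto ester F4. Its potassium enolate is then treated with a sub-stoichiometric amount (0.5 equiv) of an enantiopure (camphorsulfonyl)oxaziridine. Only the enantiomer for which the reagent's preferred face is also the face anti to the alkyne should be oxidised quickly, giving 10 by kinetic resolution; the unreacted enantiomer and any mismatched diastereomer are separated.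

3. Step 9. During the long exposure needed to cleave seven ethers, an electron-rich aryl ring may close onto the Lewis-acid-activated dienone, or the α-ketol may undergo an acyloin shift. The fallback sets out from 10 and 13 and returns at 16, moving the ether cleavage to the two robust fragments before ring 1 and the dienone exist. BBr3 on 10 should give the pentaphenol F5, and BBr3 on 13 should give the dihydroxy boronic acid F6. The nickel-catalysed step is then run on the free phenols in degassed CF3CH2OH to give the silylated heptaphenol F7. Buffered fluoride (TBAF/AcOH, THF, 0 °C) removes the C2 silicon and gives 16 without any strong acid on the finished polyphenol.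

**Further compounds**

F1 | step 7 | methyl (1R,5S)-5-acetyl-4-(3,5-dimethoxyphenyl)-1-hydroxy-2-oxo-3-(3,4,5-trimethoxyphenyl)cyclopent-3-ene-1-carboxylate | CC(=O)[C@H]1C(c2cc(OC)cc(OC)c2)=C(c2cc(OC)c(OC)c(OC)c2)C(=O)[C@@]1(O)C(=O)OC
F2 | step 7 | (3aS,6aS)-4-(3,5-dimethoxyphenyl)-6a-hydroxy-5-(3,4,5-trimethoxyphenyl)-3a,6a-dihydropentalene-1,3,6(2H)-trione | O=C1CC(=O)[C@H]2C(c3cc(OC)cc(OC)c3)=C(c3cc(OC)c(OC)c(OC)c3)C(=O)[C@@]12O
F3 | step 7 | (3aS,6aS)-4-(3,5-dimethoxyphenyl)-6a-hydroxy-1,6-dioxo-5-(3,4,5-trimethoxyphenyl)-1,3a,6,6a-tetrahydropentalen-3-yl trifluoromethanesulfonate | O=C1C=C(OS(=O)(=O)C(F)(F)F)[C@H]2C(c3cc(OC)cc(OC)c3)=C(c3cc(OC)c(OC)c(OC)c3)C(=O)[C@@]12O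
F4 | step 4 | racemic trans-methyl 4-(3,5-dimethoxyphenyl)-2-oxo-3-(3,4,5-trimethoxyphenyl)-5-[(trimethylsilyl)ethynyl]cyclopent-3-ene-1-carboxylate (racemate, relative configuration trans) | C[Si](C)(C)C#CC1C(c2cc(OC)cc(OC)c2)=C(c2cc(OC)c(OC)c(OC)c2)C(=O)C1C(=O)OC
F5 | step 9 | methyl (1R,5R)-4-(3,5-dihydroxyphenyl)-1-hydroxy-2-oxo-3-(3,4,5-trihydroxyphenyl)-5-[(trimethylsilyl)ethynyl]cyclopent-3-ene-1-carboxylate | C[Si](C)(C)C#C[C@H]1C(c2cc(O)cc(O)c2)=C(c2cc(O)c(O)c(O)c2)C(=O)[C@@]1(O)C(=O)OC
F6 | step 9 | (E)-[2-(3,5-dihydroxyphenyl)ethenyl]boronic acid | OB(O)/C=C/c1cc(O)cc(O)c1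
F7 | step 9 | (3aR,6aR)-4-(3,5-dihydroxyphenyl)-3-[(E)-2-(3,5-dihydroxyphenyl)ethenyl]-6a-hydroxy-5-(3,4,5-trihydroxyphenyl)-2-(trimethylsilyl)-3a,6a-dihydropentalene-1,6-dione | O=C1C([Si](C)(C)C)=C(/C=C/c2cc(O)cc(O)c2)[C@H]2C(c3cc(O)cc(O)c3)=C(c3cc(O)c(O)c(O)c3)C(=O)[C@@]12O
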